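**Retrosynthetic overview**

- The strategy rests on ring C (the pyranone): its adjacent carbons C3 (enol OH) and C4 (C=O) both carry oxygen, so the C3–C4 bond can be cut to two aldehyde carbons that stay linked through C4a–C8a–O1–C2.
- Key disconnection: reductive SmI2 pinacol coupling of a dialdehyde to a chromane-3,4-diol. Oxidation to the 3,4-dione and enolisation then give the 3-hydroxy-4-one, and BCl3 frees the 5-, 2'- and 5'-hydroxyls.
- The dialdehyde comes from the O1–C2 ether bond: a tetramethoxysalicylaldehyde (ring A, from 1,2,3,4-tetramethoxybenzene) is O-alkylated with an α-bromo arylacetate (ring B, from homogentisic acid), then reduced to the diol and oxidised twice.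
- Ring order: rings A and B are bought as benzene rings; ring C is the only ring built, in the key step.

Key step: step 9

Remark: the target has no stereocentre, so all chiral intermediates are carried as racemates and the chromane diol as a diastereomer mixture. Homogentisic acid and the final hydroquinone autoxidise readily and are handled under argon.

**Route**

Step 1
Reactants: 1 1,2,3,4-tetramethoxybenzene
Product: 2 2,3,4,5-tetramethoxybenzaldehyde
Conditions: Cl2CHOMe, TiCl4, CH2Cl2, 0 °C; then H2O
Reagents that add atoms: dichloromethyl methyl ether, COC(Cl)Cl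
Why: Rieche formylation, in which the TiCl4-activated electrophile attacks one of the two equivalent free positions of the symmetric electron-rich arene and aqueous work-up releases the aldehyde.

Step 2
Reactants: 2 2,3,4,5-tetramethoxybenzaldehyde
Product: 4 2,3,4,5-tetramethoxyphenol, via 2,3,4,5-tetramethoxyphenyl formate 3 (not isolated)
Conditions: mCPBA, CH2Cl2, 0 °C → rt; NaHCO3 (aq) wash; then K2CO3 (cat.), MeOH, rt
Reagents that add atoms: mCPBA (3-chloroperoxybenzoic acid), OOC(=O)c1cccc(Cl)c1
Why: Baeyer–Villiger (Dakin-type) oxidation in which the electron-rich aryl group migrates in preference to hydride, followed by methanolysis of the aryl formate.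

Step 3
Reactants: 4 2,3,4,5-tetramethoxyphenol
Product: 5 2-hydroxy-3,4,5,6-tetramethoxybenzaldehyde
Conditions: (CH2O)n, MgCl2, Et3N, MeCN, reflux; then 1 M HCl
Reagents that add atoms: paraformaldehyde (formaldehyde), C=O
Why: Magnesium-mediated ortho-formylation (Casnati–Skattebøl), in which the magnesium phenoxide delivers formaldehyde to the only free ring position and a second equivalent of formaldehyde acts as hydride acceptor to bring the new carbon to the aldehyde level.

Step 4
Reactants: 6 homogentisic acid (2,5-dihydroxyphenylacetic acid)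
Product: 7 benzyl 2-[2,5-bis(benzyloxy)phenyl]acetate
Conditions: BnBr, K2CO3, DMF (degassed, argon), rt → 50 °C
Reagents that add atoms: benzyl bromide, BrCc1ccccc1
Why: Williamson O-alkylation of both phenoxides together with SN2 esterification of the carboxylate, run with exclusion of oxygen because the hydroquinone anion autoxidises.

Step 5
Reactants: 7 benzyl 2-[2,5-bis(benzyloxy)phenyl]acetate
Product: 9 benzyl 2-bromo-2-[2,5-bis(benzyloxy)phenyl]acetate (racemic), via silyl ketene acetal 8 (not isolated)
Conditions: LiN(SiMe3)2, THF, −78 °C; Me3SiCl; then NBS, −78 °C → 0 °C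
Reagents that add atoms: N-bromosuccinimide, BrN1C(=O)CCC1=O
Why: Electrophilic α-bromination of an ester enolate equivalent, where the enolate is trapped as its silyl ketene acetal and brominated at carbon by NBS, which avoids radical conditions that would attack the benzyl ethers; the new stereocentre is formed racemic.

Step 6
Reactants: 5 2-hydroxy-3,4,5,6-tetramethoxybenzaldehyde; 9 benzyl 2-bromo-2-[2,5-bis(benzyloxy)phenyl]acetate
Product: 10 benzyl 2-[2,5-bis(benzyloxy)phenyl]-2-(2-formyl-3,4,5,6-tetramethoxyphenoxy)acetate (racemic)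
Conditions: K2CO3, DMF, rt
Reagents that add atoms: none
Why: Williamson ether synthesis in which the potassium phenoxide of 5 displaces the doubly activated secondary benzylic bromide by SN2, with mild carbonate base at room temperature so that the product does not enolise onto its own aldehyde.

Step 7
Reactants: 10 benzyl 2-[2,5-bis(benzyloxy)phenyl]-2-(2-formyl-3,4,5,6-tetramethoxyphenoxy)acetate
Product: 11 2-[2,5-bis(benzyloxy)phenyl]-2-[2-(hydroxymethyl)-3,4,5,6-tetramethoxyphenoxy]ethan-1-ol (racemic)
Conditions: LiAlH4, THF, 0 °C; then H2O, NaOH (aq) (Fieser work-up)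
Reagents that add atoms: none
Why: LiAlH4 hydride reduction takes the aryl aldehyde and the benzyl ester to primary alcohols in one operation while the aryl ethers are inert and the stereocentre is untouched.

Step 8
Reactants: 11 2-[2,5-bis(benzyloxy)phenyl]-2-[2-(hydroxymethyl)-3,4,5,6-tetramethoxyphenoxy]ethan-1-ol
Product: 12 2-{1-[2,5-bis(benzyloxy)phenyl]-2-oxoethoxy}-3,4,5,6-tetramethoxybenzaldehyde (racemic)
Conditions: Dess–Martin periodinane, NaHCO3, CH2Cl2, 0 °C → rt; short silica pad, used at once
Reagents that add atoms: none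
Why: Dess–Martin oxidation converts both primary alcohols to aldehydes under buffered, amine-free conditions, chosen because the α-aryloxy arylacetaldehyde is easily enolised.

Step 9
Reactants: 12 2-{1-[2,5-bis(benzyloxy)phenyl]-2-oxoethoxy}-3,4,5,6-tetramethoxybenzaldehyde
Product: 13 2-[2,5-bis(benzyloxy)phenyl]-5,6,7,8-tetramethoxychromane-3,4-diol (racemic mixture of diastereomers)
Conditions: SmI2 (0.1 M in THF, 2.5 equiv) added slowly to 12 (0.01 M in THF), −78 °C → −40 °C; then NH4Cl (aq)
Reagents that add atoms: none
Why: Single-electron transfer from SmI2 to the aryl aldehyde, the better acceptor of the two carbonyls, should give a samarium-bound ketyl at the future C4 that attacks the samarium-coordinated aliphatic aldehyde carbon (future C3), and a second electron converts the resulting oxygen radical into the samarium diolate, which gives the diol on work-up. The closest known reaction type is the SmI2 intramolecular pinacol coupling of 1,6-dialdehydes to cyclohexane-1,2-diols, which tolerates α-alkoxy substituents. Ring C closes in the 6-exo-trig mode through the new C3–C4 bond, with O1 and C2 already in the tether. The two new stereocentres C3 and C4 are expected mainly cis because the samarium ion bridges both oxygens, and their relation to C2 should follow the pseudo-equatorial aryl group, but no control is needed because C2, C3 and C4 all become sp2 in step 10. The selectivity needed is cyclisation over reductive cleavage of the C2–O1 aryloxy bond and over simple reduction or dimerisation, and it is secured by the conjugated aryl aldehyde being reduced first, by the fast six-membered closure, by slow addition of the reductant to the cold dilute substrate, and by leaving out HMPA and proton donors.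

Step 10
Reactants: 13 2-[2,5-bis(benzyloxy)phenyl]-5,6,7,8-tetramethoxychromane-3,4-diol
Product: 15 2-[2,5-bis(benzyloxy)phenyl]-3-hydroxy-5,6,7,8-tetramethoxy-4H-chromen-4-one, via chromane-3,4-dione 14 (not isolated)
Conditions: IBX (4 equiv), DMSO, rt → 40 °C
Reagents that add atoms: none
Why: IBX oxidises 1,2-diols to 1,2-diones without glycol cleavage, and the dione, which still carries the acidic hydrogen at C2, should enolise spontaneously to the aromatic 3-hydroxy-4-pyranone, which erases all three sp3 centres.

Step 11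
Reactants: 15 2-[2,5-bis(benzyloxy)phenyl]-3-hydroxy-5,6,7,8-tetramethoxy-4H-chromen-4-one
Product: 16 2-(2,5-dihydroxyphenyl)-3,5-dihydroxy-6,7,8-trimethoxy-4H-chromen-4-one (CNP0236469.0)
Conditions: BCl3 (excess), C6HMe5, CH2Cl2, −78 °C → 0 °C; then MeOH, H2O (degassed, argon)
Reagents that add atoms: none
Why: BCl3-mediated ether cleavage, in which the aryl benzyl ethers are cleaved at −78 °C with pentamethylbenzene as a non-basic benzyl cation trap and, on warming, only the 5-methoxy group is demethylated because it alone can chelate boron together with the C4 carbonyl oxygen.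

**Compound list**

1 | 1,2,3,4-tetramethoxybenzene | COc1ccc(OC)c(OC)c1OC | starting material
2 | 2,3,4,5-tetramethoxybenzaldehyde | COc1cc(C=O)c(OC)c(OC)c1OC | intermediate
3 | 2,3,4,5-tetramethoxyphenyl formate (not isolated) | COc1cc(OC=O)c(OC)c(OC)c1OC | intermediate
4 | 2,3,4,5-tetramethoxyphenol | COc1cc(O)c(OC)c(OC)c1OC | intermediate
5 | 2-hydroxy-3,4,5,6-tetramethoxybenzaldehyde | COc1c(OC)c(OC)c(C=O)c(O)c1OC | intermediate
6 | homogentisic acid (2,5-dihydroxyphenylacetic acid) | OC(=O)Cc1cc(O)ccc1O | starting material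
7 | benzyl 2-[2,5-bis(benzyloxy)phenyl]acetate | O=C(Cc1cc(OCc2ccccc2)ccc1OCc1ccccc1)OCc1ccccc1 | intermediate
8 | {[1-(benzyloxy)-2-[2,5-bis(benzyloxy)phenyl]ethenyl]oxy}trimethylsilane, silyl ketene acetal, E/Z mixture (not isolated) | C[Si](C)(C)OC(OCc1ccccc1)=Cc1cc(OCc2ccccc2)ccc1OCc1ccccc1 | intermediate
9 | benzyl 2-bromo-2-[2,5-bis(benzyloxy)phenyl]acetate, racemic | O=C(OCc1ccccc1)C(Br)c1cc(OCc2ccccc2)ccc1OCc1ccccc1 | intermediate
10 | benzyl 2-[2,5-bis(benzyloxy)phenyl]-2-(2-formyl-3,4,5,6-tetramethoxyphenoxy)acetate, racemic | COc1c(OC)c(OC)c(C=O)c(OC(C(=O)OCc2ccccc2)c2cc(OCc3ccccc3)ccc2OCc2ccccc2)c1OC | intermediate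
11 | 2-[2,5-bis(benzyloxy)phenyl]-2-[2-(hydroxymethyl)-3,4,5,6-tetramethoxyphenoxy]ethan-1-ol, racemic | COc1c(OC)c(OC)c(CO)c(OC(CO)c2cc(OCc3ccccc3)ccc2OCc2ccccc2)c1OC | intermediate
12 | 2-{1-[2,5-bis(benzyloxy)phenyl]-2-oxoethoxy}-3,4,5,6-tetramethoxybenzaldehyde, racemic | COc1c(OC)c(OC)c(C=O)c(OC(C=O)c2cc(OCc3ccccc3)ccc2OCc2ccccc2)c1OC | intermediate
13 | 2-[2,5-bis(benzyloxy)phenyl]-5,6,7,8-tetramethoxychromane-3,4-diol, racemic mixture of diastereomers at C2, C3 and C4 | COc1c(OC)c(OC)c2C(O)C(O)C(c3cc(OCc4ccccc4)ccc3OCc3ccccc3)Oc2c1OC | intermediate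
14 | 2-[2,5-bis(benzyloxy)phenyl]-5,6,7,8-tetramethoxychromane-3,4-dione, racemic (not isolated) | COc1c(OC)c(OC)c2C(=O)C(=O)C(c3cc(OCc4ccccc4)ccc3OCc3ccccc3)Oc2c1OC | intermediate
15 | 2-[2,5-bis(benzyloxy)phenyl]-3-hydroxy-5,6,7,8-tetramethoxy-4H-chromen-4-one | COc1c(OC)c(OC)c2c(=O)c(O)c(-c3cc(OCc4ccccc4)ccc3OCc3ccccc3)oc2c1OC | intermediate
16 | 2-(2,5-dihydroxyphenyl)-3,5-dihydroxy-6,7,8-trimethoxy-4H-chromen-4-one (CNP0236469.0) | COc1c(OC)c(O)c2c(=O)c(O)c(-c3cc(O)ccc3O)oc2c1OC | target

**Step count**

Total: 11 steps. Longest linear sequence: 9 steps (steps 1, 2, 3, 6, 7, 8, 9, 10, 11 from compound 1); the branch from compound 6 (steps 4 and 5) joins at step 6.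

**Steps most likely to fail**

1. Step 9 (pinacol ring closure). The ketyl may form at the aliphatic carbonyl and expel the aryloxide (reductive scission of the C2–O1 bond); either aldehyde may be reduced to its alcohol; or the aryl ketyl may dimerise between molecules before it cyclises. Fallback, setting out from 4 and returning at 15: ring C is built by the classical chalcone path instead.
   - Phenol 4 is C-acetylated at its only free position with acetic acid and BF3·OEt2 (90 °C) to 1-(2-hydroxy-3,4,5,6-tetramethoxyphenyl)ethan-1-one F1.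
   - Claisen–Schmidt condensation (KOH, EtOH, rt) of F1 with 2,5-bis(benzyloxy)benzaldehyde F2, made from commercial 2,5-dihydroxybenzaldehyde with BnBr and K2CO3, should give (E)-3-[2,5-bis(benzyloxy)phenyl]-1-(2-hydroxy-3,4,5,6-tetramethoxyphenyl)prop-2-en-1-one F3.
   - I2 (cat.) in DMSO at 120 °C closes ring C oxidatively to 2-[2,5-bis(benzyloxy)phenyl]-5,6,7,8-tetramethoxy-4H-chromen-4-one F4.
   - Dimethyldioxirane in acetone/CH2Cl2 epoxidises the C2=C3 bond to 2-[2,5-bis(benzyloxy)phenyl]-2,3-epoxy-5,6,7,8-tetramethoxychroman-4-one F5, which a trace of TsOH opens to the 3-hydroxyflavone 15.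
   - Direct Algar–Flynn–Oyamada oxidation of F3 is avoided because chalcones with a 6'-methoxy group tend to divert to aurones.

2. Step 8 (double oxidation to the dialdehyde). The α-aryloxy arylacetaldehyde may enolise and add to the neighbouring aryl aldehyde in a five-membered aldol closure, or hydrate and degrade on silica, so that little intact 12 reaches step 9. Fallback, setting out from 10 and returning at 12: the oxidation is avoided altogether.
   - The aryl aldehyde of 10 is masked with HC(OMe)3 and a trace of TsOH as benzyl 2-[2,5-bis(benzyloxy)phenyl]-2-[2-(dimethoxymethyl)-3,4,5,6-tetramethoxyphenoxy]acetate F6.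
   - i-Bu2AlH in toluene at −78 °C should stop the α-aryloxy ester at the aldehyde stage, giving 2-[2,5-bis(benzyloxy)phenyl]-2-[2-(dimethoxymethyl)-3,4,5,6-tetramethoxyphenoxy]acetaldehyde F7.
   - Mild acid (PPTS in wet acetone, or oxalic acid on wet silica) unmasks the very labile electron-rich acetal to give 12, which goes directly into step 9 without meeting an oxidant or an amine base.

3. Step 11 (global deprotection). Demethylation may run on from C5 to the 6-methoxy group once the C5 boron phenoxide has formed; benzyl cations may C-alkylate the electron-rich ring B; and the freed hydroquinone may air-oxidise to the quinone during work-up. Fallback, setting out from 15 and returning at 16: the two deprotections are separated.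
   - Hydrogenolysis (H2, Pd/C, EtOAc–MeOH) removes both benzyl groups without any cation, giving 2-(2,5-dihydroxyphenyl)-3-hydroxy-5,6,7,8-tetramethoxy-4H-chromen-4-one F8.
   - AlCl3 in MeCN (rt → 50 °C, argon) then cleaves only the chelated 5-methyl ether to give 16.

**Further compounds**

F1 | step 9 | 1-(2-hydroxy-3,4,5,6-tetramethoxyphenyl)ethan-1-one | COc1c(OC)c(OC)c(C(C)=O)c(O)c1OC
F2 | step 9 | 2,5-bis(benzyloxy)benzaldehyde | O=Cc1cc(OCc2ccccc2)ccc1OCc1ccccc1
F3 | step 9 | (E)-3-[2,5-bis(benzyloxy)phenyl]-1-(2-hydroxy-3,4,5,6-tetramethoxyphenyl)prop-2-en-1-one | COc1c(OC)c(OC)c(C(=O)/C=C/c2cc(OCc3ccccc3)ccc2OCc2ccccc2)c(O)c1OC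
F4 | step 9 | 2-[2,5-bis(benzyloxy)phenyl]-5,6,7,8-tetramethoxy-4H-chromen-4-one | COc1c(OC)c(OC)c2c(=O)cc(-c3cc(OCc4ccccc4)ccc3OCc3ccccc3)oc2c1OC
F5 | step 9 | 2-[2,5-bis(benzyloxy)phenyl]-2,3-epoxy-5,6,7,8-tetramethoxychroman-4-one, racemic | COc1c(OC)c(OC)c2C(=O)C3OC3(c3cc(OCc4ccccc4)ccc3OCc3ccccc3)Oc2c1OC
F6 | step 8 | benzyl 2-[2,5-bis(benzyloxy)phenyl]-2-[2-(dimethoxymethyl)-3,4,5,6-tetramethoxyphenoxy]acetate, racemic | COc1c(OC)c(OC)c(C(OC)OC)c(OC(C(=O)OCc2ccccc2)c2cc(OCc3ccccc3)ccc2OCc2ccccc2)c1OC
F7 | step 8 | 2-[2,5-bis(benzyloxy)phenyl]-2-[2-(dimethoxymethyl)-3,4,5,6-tetramethoxyphenoxy]acetaldehyde, racemic | COc1c(OC)c(OC)c(C(OC)OC)c(OC(C=O)c2cc(OCc3ccccc3)ccc2OCc2ccccc2)c1OC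
F8 | step 11 | 2-(2,5-dihydroxyphenyl)-3-hydroxy-5,6,7,8-tetramethoxy-4H-chromen-4-one | COc1c(OC)c(OC)c2c(=O)c(O)c(-c3cc(O)ccc3O)oc2c1OC
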